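**Strategy**

The target is a 2,3-dibenzylbutane-1,4-diol dibenzoate built from two C6–C3 units, so the route rests on the central C2–C3 bond of the butane chain (lignan C8–C8′). Echoing the oxidative 8–8′ coupling of lignan biosynthesis, an oxidative enolate heterocoupling unites a chiral N-acyloxazolidinone (3-benzyloxy-4-methoxyphenyl half) with a methyl ester (4-benzyloxy-3-methoxyphenyl half) and creates both adjacent methine stereocentres in one operation. The step exploits that each methine carbon sits α to an oxygenated CH2 (a latent carbonyl) and that the two halves differ only in the OH/OMe pattern of their benzene rings. Reduction, benzoylation and hydrogenolysis complete the synthesis.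

Key step: step 4

Remark: compounds 1, 4 and 7 and a solution of LDA are taken as purchased; both phenols travel as benzyl ethers, which the final hydrogenolysis removes without touching the primary alkyl benzoates.

**Route**

Step 1
Reactants: 1 3-(3-hydroxy-4-methoxyphenyl)propanoic acid
Product: 3 3-[3-(benzyloxy)-4-methoxyphenyl]propanoic acid, via benzyl ester 2 (not isolated)
Conditions: BnBr (2.3 equiv), K2CO3, DMF, 60 °C; then 2 M NaOH, MeOH, 60 °C; HCl work-up
Reagents that add atoms: benzyl bromide BrCc1ccccc1; sodium hydroxide (aqueous) [Na+].[OH-]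
Why: Williamson O-alkylation of the phenoxide (the carboxylate is benzylated as well) followed by saponification of the benzyl ester in the same flask, which leaves the aryl benzyl ether untouched.

Step 2
Reactants: 3 3-[3-(benzyloxy)-4-methoxyphenyl]propanoic acid; 4 (S)-4-benzyloxazolidin-2-one
Product: 6 (S)-4-benzyl-3-{3-[3-(benzyloxy)-4-methoxyphenyl]propanoyl}oxazolidin-2-one, via mixed pivalic anhydride 5 (not isolated)
Conditions: PivCl, Et3N, THF, −20 °C; then 4, LiCl, rt
Reagents that add atoms: none
Why: N-acylation of the oxazolidinone through the mixed pivalic anhydride, in which the hindered pivaloyl carbonyl directs attack to the arylpropanoyl carbonyl, the auxiliary stereocentre not being touched.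

Step 3
Reactants: 7 methyl 3-(4-hydroxy-3-methoxyphenyl)propanoate
Product: 8 methyl 3-[4-(benzyloxy)-3-methoxyphenyl]propanoate
Conditions: BnBr, K2CO3, acetone, reflux
Reagents that add atoms: benzyl bromide BrCc1ccccc1
Why: Williamson ether synthesis on the phenoxide under conditions that do not affect the methyl ester.

Step 4
Reactants: 6 (S)-4-benzyl-3-{3-[3-(benzyloxy)-4-methoxyphenyl]propanoyl}oxazolidin-2-one; 8 methyl 3-[4-(benzyloxy)-3-methoxyphenyl]propanoate (1.5 equiv)
Product: 11 methyl (2R,3R)-4-[(S)-4-benzyl-2-oxooxazolidin-3-yl]-3-[3-(benzyloxy)-4-methoxybenzyl]-2-[4-(benzyloxy)-3-methoxybenzyl]-4-oxobutanoate, via imide lithium enolate 9 (not isolated), via ester lithium enolate 10 (not isolated)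
Conditions: LDA (2.6 equiv), THF, −78 °C; then Fe(acac)3 (2.2 equiv), −78 °C → rt; 1 M HCl quench
Reagents that add atoms: none
Why: Both partners are deprotonated to lithium enolates (chelated (Z)-imide enolate 9 and ester enolate 10) that form a mixed aggregate; single-electron oxidation by Fe(III) generates an α-carbonyl radical inside this aggregate, the partner enolate captures it, and a second electron transfer delivers the 1,4-dicarbonyl, so the C8–C8′ bond and both methine stereocentres arise in one operation. The closest known reaction type is the Fe(III)- or Cu(II)-mediated intermolecular oxidative heterocoupling of an N-acyloxazolidinone enolate with an ester enolate to give 2,3-disubstituted succinates, the laboratory counterpart of the oxidative 8–8′ coupling of lignan biosynthesis. No ring is closed. C3 (the imide α-carbon) is controlled by the (S)-4-benzyl auxiliary, the new bond forming on the enolate face remote from the benzyl group, which gives R; C2 (the ester α-carbon) is controlled only by relative topicity, an open transition state that keeps the two arylmethyl groups apart being expected to favour the like (2R,3R) isomer. The step needs cross-coupling over homo-coupling, which the different enolate classes (imide versus ester, differing in oxidation potential and aggregation) should secure; the homodimers (a bis-imide and a diester) and any (2S,3R) epimer should be separable by chromatography.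

Step 5
Reactants: 11 methyl (2R,3R)-4-[(S)-4-benzyl-2-oxooxazolidin-3-yl]-3-[3-(benzyloxy)-4-methoxybenzyl]-2-[4-(benzyloxy)-3-methoxybenzyl]-4-oxobutanoate
Product: 12 (2R,3R)-2-[3-(benzyloxy)-4-methoxybenzyl]-3-[4-(benzyloxy)-3-methoxybenzyl]butane-1,4-diol
Conditions: LiAlH4, THF, 0 °C → rt; aqueous NaOH work-up
Reagents that add atoms: none
Why: LiAlH4 reduction of both acyl groups (exocyclic imide carbonyl and methyl ester) to primary alcohols with release of the auxiliary, no epimerizable intermediate being exposed to base, so both stereocentres should be retained.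

Step 6
Reactants: 12 (2R,3R)-2-[3-(benzyloxy)-4-methoxybenzyl]-3-[4-(benzyloxy)-3-methoxybenzyl]butane-1,4-diol
Product: 13 (2R,3R)-2-[3-(benzyloxy)-4-methoxybenzyl]-3-[4-(benzyloxy)-3-methoxybenzyl]butane-1,4-diyl dibenzoate
Conditions: BzCl (2.5 equiv), pyridine, DMAP (cat.), CH2Cl2, 0 °C → rt
Reagents that add atoms: benzoyl chloride O=C(Cl)c1ccccc1
Why: DMAP-catalysed acylation (esterification) of the two unhindered primary alcohols, which does not involve the stereocentres.

Step 7
Reactants: 13 (2R,3R)-2-[3-(benzyloxy)-4-methoxybenzyl]-3-[4-(benzyloxy)-3-methoxybenzyl]butane-1,4-diyl dibenzoate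
Product: 14 (2R,3R)-2-(3-hydroxy-4-methoxybenzyl)-3-(4-hydroxy-3-methoxybenzyl)butane-1,4-diyl dibenzoate
Conditions: H2 (1 atm), 10% Pd/C, EtOAc/EtOH, rt
Reagents that add atoms: none
Why: Catalytic hydrogenolysis of the two aryl benzyl ethers, to which primary alkyl benzoates, aryl methyl ethers and the two stereocentres are inert under neutral conditions.

**Compound list**

1 | 3-(3-hydroxy-4-methoxyphenyl)propanoic acid | COc1ccc(CCC(=O)O)cc1O | starting material
2 | benzyl 3-[3-(benzyloxy)-4-methoxyphenyl]propanoate | COc1ccc(CCC(=O)OCc2ccccc2)cc1OCc1ccccc1 | intermediate (not isolated)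
3 | 3-[3-(benzyloxy)-4-methoxyphenyl]propanoic acid | COc1ccc(CCC(=O)O)cc1OCc1ccccc1 | intermediate
4 | (S)-4-benzyloxazolidin-2-one | O=C1N[C@@H](Cc2ccccc2)CO1 | starting material
5 | 3-[3-(benzyloxy)-4-methoxyphenyl]propanoic pivalic anhydride | COc1ccc(CCC(=O)OC(=O)C(C)(C)C)cc1OCc1ccccc1 | intermediate (not isolated)
6 | (S)-4-benzyl-3-{3-[3-(benzyloxy)-4-methoxyphenyl]propanoyl}oxazolidin-2-one | COc1ccc(CCC(=O)N2[C@@H](Cc3ccccc3)COC2=O)cc1OCc1ccccc1 | intermediate
7 | methyl 3-(4-hydroxy-3-methoxyphenyl)propanoate | COC(=O)CCc1ccc(O)c(OC)c1 | starting material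
8 | methyl 3-[4-(benzyloxy)-3-methoxyphenyl]propanoate | COC(=O)CCc1ccc(OCc2ccccc2)c(OC)c1 | intermediate
9 | lithium (Z)-enolate of imide 6 | [Li+].COc1ccc(C/C=C(\[O-])N2[C@@H](Cc3ccccc3)COC2=O)cc1OCc1ccccc1 | intermediate (not isolated)
10 | lithium enolate of ester 8 | [Li+].CO/C([O-])=C\Cc1ccc(OCc2ccccc2)c(OC)c1 | intermediate (not isolated)
11 | methyl (2R,3R)-4-[(S)-4-benzyl-2-oxooxazolidin-3-yl]-3-[3-(benzyloxy)-4-methoxybenzyl]-2-[4-(benzyloxy)-3-methoxybenzyl]-4-oxobutanoate | COc1ccc(C[C@@H](C(=O)N2[C@@H](Cc3ccccc3)COC2=O)[C@H](C(=O)OC)Cc2ccc(OCc3ccccc3)c(OC)c2)cc1OCc1ccccc1 | intermediate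
12 | (2R,3R)-2-[3-(benzyloxy)-4-methoxybenzyl]-3-[4-(benzyloxy)-3-methoxybenzyl]butane-1,4-diol | COc1ccc(C[C@@H](CO)[C@H](CO)Cc2ccc(OCc3ccccc3)c(OC)c2)cc1OCc1ccccc1 | intermediate
13 | (2R,3R)-2-[3-(benzyloxy)-4-methoxybenzyl]-3-[4-(benzyloxy)-3-methoxybenzyl]butane-1,4-diyl dibenzoate | COc1ccc(C[C@@H](COC(=O)c2ccccc2)[C@H](COC(=O)c2ccccc2)Cc2ccc(OCc3ccccc3)c(OC)c2)cc1OCc1ccccc1 | intermediate
14 | (2R,3R)-2-(3-hydroxy-4-methoxybenzyl)-3-(4-hydroxy-3-methoxybenzyl)butane-1,4-diyl dibenzoate | COc1ccc(C[C@@H](COC(=O)c2ccccc2)[C@H](COC(=O)c2ccccc2)Cc2ccc(O)c(OC)c2)cc1O | target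

**Count**

Total step count: 7. Longest linear sequence: 6 (steps 1, 2, 4, 5, 6, 7).

**Steps most likely to fail**

Step 4. The configuration at the ester α-carbon (C2 of 11) may be poorly controlled in the bond-forming event, because the auxiliary governs only the imide α-carbon. The fallback replaces kinetic control by thermodynamic funnelling and sets out from 11, taken on together with its C2 epimer methyl (2S,3R)-4-[(S)-4-benzyl-2-oxooxazolidin-3-yl]-3-[3-(benzyloxy)-4-methoxybenzyl]-2-[4-(benzyloxy)-3-methoxybenzyl]-4-oxobutanoate F1. LiBH4/MeOH (1.2 equiv each) in THF at 0 °C should reduce only the imide carbonyl. The γ-hydroxy esters should then close to the trans-lactone (3R,4R)-4-[3-(benzyloxy)-4-methoxybenzyl]-3-[4-(benzyloxy)-3-methoxybenzyl]dihydrofuran-2(3H)-one F2 and its cis epimer (3S,4R)-4-[3-(benzyloxy)-4-methoxybenzyl]-3-[4-(benzyloxy)-3-methoxybenzyl]dihydrofuran-2(3H)-one F3. The auxiliary-controlled centre is now the non-enolizable β-carbon, so DBU in toluene at 80 °C should epimerize only the lactone α-carbon and funnel F3 into the thermodynamically preferred trans-lactone F2. LiAlH4 in THF then opens F2 to diol 12, where the route is rejoined.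

Step 5. Hydride may attack the endocyclic carbamate carbonyl of the hindered, doubly branched imide and open the oxazolidinone ring instead of releasing it. The fallback removes the auxiliary hydrolytically before any reduction and sets out from 11. LiOH/H2O2 in THF/H2O at 0 °C (hydroperoxide selects the exocyclic carbonyl) should give the half-ester (2R,3R)-2-[3-(benzyloxy)-4-methoxybenzyl]-3-[4-(benzyloxy)-3-methoxybenzyl]-4-methoxy-4-oxobutanoic acid F4. LiAlH4 in THF then reduces acid and ester together to diol 12, where the route is rejoined.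

Step 7. Hydrogenolysis of the two aryl benzyl ethers may stall through catalyst deactivation. The fallback changes the cleavage from hydrogenolysis to Lewis-acid debenzylation and sets out from 13. BCl3 with pentamethylbenzene as cation scavenger in CH2Cl2 at −78 °C should remove both benzyl groups while sparing the aryl methyl ethers and the benzoates, and gives 14 directly; this fallback makes no new compound (F0).

**Further compounds**

F1 | step 4 | methyl (2S,3R)-4-[(S)-4-benzyl-2-oxooxazolidin-3-yl]-3-[3-(benzyloxy)-4-methoxybenzyl]-2-[4-(benzyloxy)-3-methoxybenzyl]-4-oxobutanoate | COc1ccc(C[C@@H](C(=O)N2[C@@H](Cc3ccccc3)COC2=O)[C@@H](C(=O)OC)Cc2ccc(OCc3ccccc3)c(OC)c2)cc1OCc1ccccc1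
F2 | step 4 | (3R,4R)-4-[3-(benzyloxy)-4-methoxybenzyl]-3-[4-(benzyloxy)-3-methoxybenzyl]dihydrofuran-2(3H)-one | COc1ccc(C[C@H]2COC(=O)[C@@H]2Cc2ccc(OCc3ccccc3)c(OC)c2)cc1OCc1ccccc1
F3 | step 4 | (3S,4R)-4-[3-(benzyloxy)-4-methoxybenzyl]-3-[4-(benzyloxy)-3-methoxybenzyl]dihydrofuran-2(3H)-one | COc1ccc(C[C@H]2COC(=O)[C@H]2Cc2ccc(OCc3ccccc3)c(OC)c2)cc1OCc1ccccc1
F4 | step 5 | (2R,3R)-2-[3-(benzyloxy)-4-methoxybenzyl]-3-[4-(benzyloxy)-3-methoxybenzyl]-4-methoxy-4-oxobutanoic acid | COc1ccc(C[C@@H](C(=O)O)[C@H](C(=O)OC)Cc2ccc(OCc3ccccc3)c(OC)c2)cc1OCc1ccccc1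
F0 | step 7 | none | none
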